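## Remarks on the chemistry (corrections and assumptions)

- **Numbering.** Ring A is C1–C6: C1 ketone, C2 with the CH(Ph)CH2CO2H chain, C3 with the ring B oxygen, C4 acyl-bearing, C5 enol OH, C6 quaternary. Ring B is O1′, C2′, C3′, C4′. The cyclobutane is Ca (isopropenyl), Cb (CH2), Cc (carries the CH2 link to C6), Cd (CMe2). "CBM" in names means the {[(1R,3S)-2,2-dimethyl-3-(prop-1-en-2-yl)cyclobutyl]methyl} group.
- **Carbon count of the terpene piece.** Cleaving the ring alkene of α-pinene leaves a CH2CO2H arm, one carbon more than the single CH2 between Cc and C6. (1S,5S)-(−)-Verbenone, the allylic oxidation product of (−)-α-pinene, cleaves to the acid with CO2H directly on the ring, so the route starts there. Its two stereocentres map onto (1R,3S) of the CBM group with the correct cis relationship.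
- **Symmetry.** The mirror relationship about the C3···C6 axis holds for the phenol before acylation (13), not for the tigloyl ketone. It is used at that stage, where C2 and C4 are equivalent.
- **Iodination.** Electrophilic iodination of a 3,5-dialkoxyphenol is not reliably para. The iodide is therefore placed by directed lithiation between the two acetal oxygens of a silyl-protected phenol.
- **Precursor redesign.** Methyl ethers on O1 and O5 would have to be cleaved with BBr3 or hot thiolate, which neither the isopropenylcyclobutane nor ring B would survive. Methoxymethyl (MOM) ethers replace them; the bonds formed in the key step and the skeletons of 18 and 20 are unchanged.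
- **Acylation.** A Lewis-acid acylation with tigloyl chloride is replaced by addition of an aryllithium to the Weinreb amide, for the same reason.
- **Assumption.** Commercial 1 is taken to be of high enantiomeric purity; if not, it would be made from (1S,5S)-(−)-α-pinene of ≥97 % ee by allylic oxidation.
- **Assumption.** The sense of induction is assigned by analogy in step 17 and is not assigned in advance in steps 13 and 19; for each chiral catalyst it would be confirmed on a model before scale-up.

## Structural features

The target is a dearomatised acylphloroglucinol: ring A is a cyclohexadienone (C1 ketone, C2=C3, C4=C5 enol) whose only sp3 atom, C6, is quaternary and carries a prenyl and a cyclobutylmethyl group. Ring B, a trans-2,3-dimethyl-2,3-dihydropyran-4-one (O1′ on C3, C4′ ketone on C4), is fused across C3–C4, and C2 carries a CH(Ph)CH2CO2H chain. The cyclobutane is cis-1,3-disubstituted across a gem-dimethyl carbon, with isopropenyl on Ca and the CH2 link on Cc, which is the carbon pattern of a cleaved pinane. The six stereocentres form four groups that cannot relay to one another: the adjacent pair C2′/C3′, the benzylic carbon on C2, the quaternary C6, and the 1,3-pair on the cyclobutane. Fragile features are the isopropenylcyclobutane (a cation at the isopropenyl carbon ring-expands, a radical on the exocyclic CH2 ring-opens), C3′ (epimerisable), ring B as a whole (opens by retro-oxa-Michael in base), the prenyl group and the β-tricarbonyl array. The real difficulties are telling the three phloroglucinol oxygens apart, so that ring B sits on O3, and creating C6 with two similar CH2R groups far from any stereocentre. The key step exploits that O1′–C2′ lies β to the C4′ carbonyl and C3′ lies α to it. An aromatic tigloyl ketone with one free hydroxyl on C3 closes ring B by conjugate addition; C2′ needs a catalyst and C3′ equilibrates to trans.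

## Logic of the disconnections

**29 ⇒ 28.** The acid is reconnected to the C1 oxygen as an enol lactone. This hides the carboxyl group and O1 during the C6 alkylation and leaves O5–H as the only acidic site. The forward hydrolysis must be mild enough not to open ring B.

**28 ⇒ 25 + 27.** The C6–CH2 bond to the prenyl group is cut. Removing the prenyl group re-aromatises ring A, so everything earlier is arene chemistry. The forward step must alkylate carbon rather than O5, C6 rather than C2, through the unsubstituted allyl terminus, and on one face under catalyst control.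

**25 ⇒ 23 + 24.** The benzylic C–Ph bond is cut. Conjugate addition of an aryl group to a coumarin is a dependable way to set this centre, and the cut removes a stereocentre and leaves a flat lactone. The catalyst must dominate a substrate that has a peri oxygen (O3) next to the reacting carbon.

**23 ⇒ 22 ⇒ 21.** The C2–CH bond and then the O1 ester bond are cut. C2 is the only unsubstituted ring carbon and O1–H the only non-chelated hydroxyl, so both bonds form without regiochemical choice. The forward hydroarylation must be 6-endo and must leave the isopropenyl group alone.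

**21 ⇒ 20.** The two MOM groups are restored on O1 and O5. They are what makes O3 unique in the key step, and they can be removed without protic acid.

**20 ⇒ 18 (key).** O1′–C2′ is cut, opening ring B to the tigloyl ketone. This removes both ring B stereocentres and one ring. The forward step needs face selection at C2′ and a single free ortho hydroxyl.

**18 ⇒ 14 + 16, 14 ⇒ 13.** The aryl–acyl bond C4–C4′ is cut to an aryl anion and an acyl cation equivalent, and the bromine handle is then removed. In 13 the two positions ortho to the hydroxyl are equivalent, so no regiochemical decision arises. The forward step needs halogen–lithium exchange on a phenoxide and clean 1,2-addition.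

**13 ⇒ 12 ⇒ 10 + 5.** After restoring the silyl group, the aryl–CH2 bond at C6 is cut. This is the convergent joint between the arene and the terpene halves. The forward coupling must join a primary alkylzinc to a di-ortho-substituted aryl iodide without building a long-lived radical or a cation at the cyclobutylcarbinyl carbon.

**10 ⇒ 8 ⇒ 7 ⇒ 6.** The C–I bond and then the protecting groups are removed. The bulky silyl ether marks O3 and shields its neighbours, so lithiation goes between the two acetals. The forward sequence needs a clean mono-silylation of a symmetric triol.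

**5 ⇒ 4 ⇒ 3 ⇒ 2 ⇒ 1.** Functional group changes lead back to the acid; the exocyclic C=CH2 is cut to a methyl ketone, and the ketone and acid are reconnected as the ring alkene of 1. Compound 1 supplies both stereocentres, the gem-dimethyl group and the correct arm length. The forward olefination must not epimerise the carbon next to the ketone.

**16 ⇐ 15 and 27 ⇐ 26.** These are one-step reagent preparations.

## Other disconnections considered

**Alternative 1:** The cut goes through the four-membered ring (Cb–Ca and Cc–Cd).
- Forward step: amide A3 would be activated (Tf2O, hindered pyridine) and combined with ethyl pent-4-enoate A2 in a keteniminium [2+2] cycloaddition; hydrolysis would give cyclobutanone A1. Cc would be set by the auxiliary (used as whichever enantiomer delivers A1), with the gem-dimethyl carbon already next to the carbonyl.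
- In its favour: it is independent of the terpene pool and either enantiomer is accessible. The Ca carbonyl would let the acid- and radical-sensitive isopropenyl group be introduced late. On this last point it is better than the chosen plan, which carries that group through thirteen later steps.
- Against it here: only one of the two ring stereocentres is made. The cis relationship would have to be created when the three-carbon unit is attached at Ca and the oxygen removed. Auxiliary-controlled cycloadditions to unactivated terminal alkenes are not reliably highly selective. The propanoate arm of A1 has the right length only for a plan that builds ring A from an open chain, not for an aryl–CH2 coupling.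
- Comparison: structurally, the chosen plan takes both centres, their cis relationship and the gem-dimethyl group from 1 without any stereochemical decision. Mechanistically both are sound. In step count the alternative would need about three more steps for the cyclobutane alone, and it addresses a part of the molecule that is not the real difficulty.

**Alternative 2:** The cut is C1–C2 of ring A, made last.
- Forward step: the open-chain precursor A5 would be deprotonated at C2, which is vinylogous to the C4′ carbonyl. The dienolate would attack the methyl ester to give A4, and fluoride would then free the acid.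
- In its favour: no dearomatisation is needed. C6 would be created in an acyclic β-keto ester by enolate alkylation, which is potentially better control than a late dearomative prenylation; on this point it is the better plan. The ring B oxygen is placed by construction (equal). The final deprotection is milder than a hydrolysis (equal or slightly better).
- Against it here: A5 carries all six stereocentres and a quaternary β-keto ester that could fragment by retro-Claisen cleavage under the basic conditions of its own cyclisation. The electrophilic ester is neopentyl-like. Deprotonation must choose C2 over C3′, whose enolate would open ring B. A5 needs a long linear assembly.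
- Comparison: structurally it trades an easy aromatic ring for a crowded acyclic triketone. Mechanistically the closure is plausible but competes with fragmentation, whereas 18 has one free nucleophile and one acceptor. It is expected to be several steps longer because nothing in it is symmetric.

**Alternative 3:** The cut takes ring A apart into a four-carbon and a two-carbon piece (C4–C5 and C2–C3 formed, C5–C6 re-formed).
- Forward step: heating cyclobutenone A7 with alkoxyacetylene A8 would bring about electrocyclic opening, [2+2] addition, a second opening and 6π closure (Danheiser benzannulation) to give phenol A6.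
- In its favour: the three oxygen atoms are different from the outset, which costs the chosen plan steps 5, 6, 9 and 14; on this point it is better. C2′ and C3′ come from the chiral pool without asymmetric catalysis (equal or better for reliability). The reaction is neutral and thermal, which suits the isopropenylcyclobutane (equal).
- Against it here: A7 would need alkylation of a cyclobutenone enolate with the hindered iodide 5, and A8 a multi-step synthesis. Ring B would then have to be closed by acylation at C4 under acid, which the isopropenyl group is unlikely to tolerate and which must choose C4 over C2. The ethyl ether on O1 has the same removal problem as a methyl ether.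
- Comparison: structurally it is elegant for oxygen differentiation but moves the acid problem to a later and worse place. Mechanistically the ring construction is sound. The step count is judged similar or longer once A7 and A8 are included.

Key step: step 13

## Route

Step 1
Reactants: 1 (1S,5S)-(−)-verbenone
Product: 2 (1S,3R)-3-acetyl-2,2-dimethylcyclobutane-1-carboxylic acid (cis-pinononic acid)
Conditions: RuCl3·xH2O (2 mol %), NaIO4 (4.2 equiv), EtOAc/MeCN/H2O, rt
Reagents that add atoms: sodium periodate, [Na+].[O-]I(=O)(=O)=O
Why: RuO4 formed in situ cleaves the enone C=C, and the α-keto acid first formed loses CO2 oxidatively, so the carboxyl group ends up directly on the ring. Neither ring stereocentre is touched, so the cis relationship of 1 is kept.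

Step 2
Reactants: 2 (1S,3R)-3-acetyl-2,2-dimethylcyclobutane-1-carboxylic acid
Product: 3 (1S,3S)-2,2-dimethyl-3-(prop-1-en-2-yl)cyclobutane-1-carboxylic acid
Conditions: Ph3PCH3Br (2.2 equiv), KN(SiMe3)2 (3.1 equiv), THF, 0 °C → rt; aq. HCl work-up
Reagents that add atoms: methyltriphenylphosphonium bromide, C[P+](c1ccccc1)(c1ccccc1)c1ccccc1.[Br-]
Why: Wittig methylenation of the methyl ketone on the potassium carboxylate, which is inert to the ylide. A fast reaction at low temperature with a non-nucleophilic base should limit enolisation at the ring carbon next to the ketone, so the cis relationship is retained.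

Step 3
Reactants: 3 (1S,3S)-2,2-dimethyl-3-(prop-1-en-2-yl)cyclobutane-1-carboxylic acid
Product: 4 [(1S,3S)-2,2-dimethyl-3-(prop-1-en-2-yl)cyclobutyl]methanol
Conditions: LiAlH4, THF, 0 °C → rt
Reagents that add atoms: none
Why: Hydride reduction of the acid to the primary alcohol; the isolated alkene and both stereocentres are inert.

Step 4
Reactants: 4 [(1S,3S)-2,2-dimethyl-3-(prop-1-en-2-yl)cyclobutyl]methanol
Product: 5 (1S,3S)-1-(iodomethyl)-2,2-dimethyl-3-(prop-1-en-2-yl)cyclobutane
Conditions: PPh3, I2, imidazole, CH2Cl2, 0 °C → rt
Reagents that add atoms: iodine, II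
Why: Appel iodination; iodide displaces the alkoxyphosphonium group at the primary carbon, so no cation forms next to the four-membered ring.

Step 5
Reactants: 6 phloroglucinol (benzene-1,3,5-triol)
Product: 7 5-{[tri(propan-2-yl)silyl]oxy}benzene-1,3-diol
Conditions: 6 (3 equiv), chlorotri(propan-2-yl)silane (1 equiv), imidazole, DMF, 0 °C → rt
Reagents that add atoms: chlorotri(propan-2-yl)silane, CC(C)[Si](Cl)(C(C)C)C(C)C
Why: Silylation with the cheap triol in excess should give mainly the mono-ether, and unreacted 6 is removed by aqueous washing. The three hydroxyls are equivalent, so there is no regiochemical issue.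

Step 6
Reactants: 7 5-{[tri(propan-2-yl)silyl]oxy}benzene-1,3-diol
Product: 8 [3,5-bis(methoxymethoxy)phenoxy]tri(propan-2-yl)silane
Conditions: chloro(methoxy)methane (2.6 equiv), i-Pr2NEt (3 equiv), CH2Cl2, 0 °C → rt
Reagents that add atoms: chloro(methoxy)methane, COCCl
Why: Standard O-alkylation of both phenols to MOM ethers. The silyl ether now marks the oxygen that becomes O3.

Step 7
Reactants: 8 [3,5-bis(methoxymethoxy)phenoxy]tri(propan-2-yl)silane
Product: 10 [4-iodo-3,5-bis(methoxymethoxy)phenoxy]tri(propan-2-yl)silane, via aryllithium 9 (not isolated)
Conditions: n-BuLi (1.1 equiv), THF, 0 °C; then I2, −78 °C → rt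
Reagents that add atoms: iodine, II
Why: Directed ortho-metalation at the carbon flanked by two MOM ethers, which is the most acidic site; the bulky silyl ether shields its own neighbours. Iodine then traps the aryllithium at the future C6.

Step 8
Reactants: 5 (1S,3S)-1-(iodomethyl)-2,2-dimethyl-3-(prop-1-en-2-yl)cyclobutane; 10 [4-iodo-3,5-bis(methoxymethoxy)phenoxy]tri(propan-2-yl)silane
Product: 12 [4-CBM-3,5-bis(methoxymethoxy)phenoxy]tri(propan-2-yl)silane, via alkylzinc iodide 11 (not isolated)
Conditions: 5, Zn dust, LiCl, THF, 40 °C; then 10, Pd(OAc)2 (2 mol %), 2-dicyclohexylphosphino-2′,6′-dimethoxybiphenyl (4 mol %), THF, rt → 45 °C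
Reagents that add atoms: none
Why: Negishi coupling of a primary alkylzinc with an aryl iodide. The electron-rich biaryl phosphine is chosen for di-ortho-substituted partners and for fast reductive elimination ahead of β-hydride loss. No stereocentre is involved, and the descriptor at Cc changes from S to R only through the priority rules.

Step 9
Reactants: 12 [4-CBM-3,5-bis(methoxymethoxy)phenoxy]tri(propan-2-yl)silane
Product: 13 4-CBM-3,5-bis(methoxymethoxy)phenol
Conditions: Bu4NF (1.1 equiv), THF, 0 °C
Reagents that add atoms: none
Why: Fluoride cleaves the aryl silyl ether selectively; MOM ethers and the alkene are inert.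

Step 10
Reactants: 13 4-CBM-3,5-bis(methoxymethoxy)phenol
Product: 14 2-bromo-4-CBM-3,5-bis(methoxymethoxy)phenol
Conditions: N-bromosuccinimide (1.0 equiv), CH2Cl2, −78 °C
Reagents that add atoms: N-bromosuccinimide, O=C1CCC(=O)N1Br
Why: Electrophilic bromination of a very electron-rich phenol, far faster than any reaction at the isopropenyl group. The two free positions are equivalent and the para position is blocked, so one monobromide is expected.

Step 11
Reactants: 15 tigloyl chloride ((E)-2-methylbut-2-enoyl chloride)
Product: 16 (E)-N-methoxy-N,2-dimethylbut-2-enamide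
Conditions: MeNHOMe·HCl, Et3N, CH2Cl2, 0 °C
Reagents that add atoms: N,O-dimethylhydroxylamine hydrochloride, CNOC.Cl
Why: Amide formation from the acid chloride; the E geometry is untouched.

Step 12
Reactants: 14 2-bromo-4-CBM-3,5-bis(methoxymethoxy)phenol; 16 (E)-N-methoxy-N,2-dimethylbut-2-enamide
Product: 18 (E)-1-[3-CBM-6-hydroxy-2,4-bis(methoxymethoxy)phenyl]-2-methylbut-2-en-1-one, via dilithiated phenol 17 (not isolated)
Conditions: n-BuLi (1.05 equiv), THF, −78 °C; t-BuLi (2.1 equiv), −78 °C; then 16, −78 → −40 °C; AcOH, −78 °C
Reagents that add atoms: none
Why: Deprotonation of the phenol, bromine–lithium exchange and Weinreb ketone synthesis. The chelated tetrahedral adduct survives until the cold acidic quench, so the phenoxide and the enone never coexist and no uncatalysed ring closure can start. No Lewis acid is needed.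

Step 13
Reactants: 18 (E)-1-[3-CBM-6-hydroxy-2,4-bis(methoxymethoxy)phenyl]-2-methylbut-2-en-1-one
Product: 20 (2R,3R)-6-CBM-5,7-bis(methoxymethoxy)-2,3-dimethylchroman-4-one, via cis epimer 19 (not isolated)
Conditions: 1-[3,5-bis(trifluoromethyl)phenyl]-3-(6′-methoxycinchonan-9-yl)thiourea (10 mol %, 9-epi-quinine or 9-epi-quinidine series, using the pseudoenantiomer that gives 2′R), PhCl, 0 °C → rt, held until C3′ has equilibrated
Reagents that add atoms: none
Why: The quinuclidine nitrogen of the catalyst deprotonates the C3 hydroxyl (acidified by the ortho ketone) while the thiourea binds the C4′ carbonyl; the phenoxide adds to C2′ of the enone and the resulting enol is protonated at C3′. The closest known reaction type is the cinchona-alkaloid-catalysed intramolecular oxa-Michael addition of 2′-hydroxyaryl tigloyl ketones to 2,3-dimethylchroman-4-ones. Ring B closes in the 6-endo-trig mode through the new O1′–C2′ bond. C2′ is set by the catalyst, which exposes one face of the enone. C3′ is not set kinetically: the cis epimer 19 and 20 interconvert through the enol and should settle on the trans isomer with both methyl groups equatorial. The step needs regioselectivity (O3, not O5, must close the ring), which the MOM ether on O5 secures by leaving a single free ortho hydroxyl; the unactivated isopropenyl group does not compete. The E geometry of the tigloyl unit defines how the enone sits in the catalyst, and the weak base and low temperature are meant to allow enolisation at C3′ without retro-oxa-Michael opening, which would erase C2′.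

Step 14
Reactants: 20 (2R,3R)-6-CBM-5,7-bis(methoxymethoxy)-2,3-dimethylchroman-4-one
Product: 21 (2R,3R)-6-CBM-5,7-dihydroxy-2,3-dimethylchroman-4-one
Conditions: ZnBr2 (2.2 equiv), n-PrSH (4 equiv), CH2Cl2, 0 °C, 10 min
Reagents that add atoms: none
Why: Lewis-acid-assisted transfer of the methoxymethyl group to the thiol, a brief aprotic acetal cleavage. It avoids the aqueous or methanolic strong acid that could protonate the isopropenyl group and trigger ring expansion.

Step 15
Reactants: 21 (2R,3R)-6-CBM-5,7-dihydroxy-2,3-dimethylchroman-4-one
Product: 22 (2R,3R)-6-CBM-5-hydroxy-2,3-dimethyl-4-oxochroman-7-yl prop-2-ynoate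
Conditions: propiolic acid (1.2 equiv), DCC (1.2 equiv), DMAP (2 mol %), CH2Cl2, −20 → 0 °C
Reagents that add atoms: propiolic acid, C#CC(=O)O
Why: Steglich esterification. The C5 hydroxyl is locked in a hydrogen bond to the C4′ carbonyl, so only the O1 hydroxyl (position 7 of the chromanone) should be acylated.

Step 16
Reactants: 22 (2R,3R)-6-CBM-5-hydroxy-2,3-dimethyl-4-oxochroman-7-yl prop-2-ynoate
Product: 23 coumarin: 21 with a lactone ring O1–C(=O)–CH=CH–C2 fused on ring A (positions 7 and 8 of the chromanone), C5–OH free, 2′R,3′R
Conditions: [(2-biphenylyl)(t-Bu)2P]Au(NCMe)SbF6 (3 mol %), 1,2-dichloroethane, rt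
Reagents that add atoms: none
Why: Monovalent gold activates the alkyne, and C2, the only free ring position, attacks its terminal carbon (6-endo-dig hydroarylation of an aryl alkynoate) to give the coumarin after protodeauration. The alkyne is activated far more readily than the isopropenyl alkene.

Step 17
Reactants: 23 coumarin (lactone O1–C(=O)–CH=CH–C2 on ring A); 24 phenylboronic acid
Product: 25 (4S)-4-phenyl-3,4-dihydrocoumarin: 23 with phenyl added to the lactone carbon attached to C2, 2′R,3′R
Conditions: 24 (5 equiv), Rh(acac)(C2H4)2 (3 mol %), (S)-SEGPHOS (3.3 mol %), 1,4-dioxane/H2O (10:1), 60 °C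
Reagents that add atoms: none
Why: Hayashi–Miyaura addition: the aryl–rhodium species inserts the coumarin C=C on the face fixed by the diphosphine, and water protonates the rhodium enolate. By analogy with simple coumarins the (S)-ligand is expected to give the 4S centre, and the remote substrate stereocentres should not interfere.

Step 18
Reactants: 26 prenol (3-methylbut-2-en-1-ol)
Product: 27 tert-butyl 3-methylbut-2-en-1-yl carbonate
Conditions: Boc2O (1.2 equiv), Bu4NHSO4 (5 mol %), 30 % aq. NaOH, CH2Cl2, 0 °C → rt
Reagents that add atoms: di-tert-butyl dicarbonate, CC(C)(C)OC(=O)OC(=O)OC(C)(C)C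
Why: Phase-transfer O-acylation of the allylic alcohol gives a prenyl donor that ionises under neutral conditions.

Step 19
Reactants: 25 (4S)-4-phenyl-3,4-dihydrocoumarin with free C5–OH; 27 tert-butyl 3-methylbut-2-en-1-yl carbonate
Product: 28 dearomatised enol lactone: 25 with a prenyl group on C6 (ring A: C5 ketone, C3=C4, C1=C2 as enol lactone); C6 is S by the sequence rule here and has the arrangement that is R in 29
Conditions: 27 (1.3 equiv), Pd2(dba)3·CHCl3 (2.5 mol %), trans-N,N′-bis[2-(diphenylphosphanyl)benzoyl]cyclohexane-1,2-diamine (7.5 mol %, enantiomer giving 6S in 28), toluene, 0 °C → rt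
Reagents that add atoms: none
Why: Proposed new method: zerovalent palladium ionises 27 to a cationic η3-prenyl complex, CO2 and tert-butoxide, which deprotonates the C5 hydroxyl; the ion-paired phenoxide is alkylated at C6 (ortho to O5, para to O3) through the unsubstituted allyl terminus, and any O5 prenyl ether is re-ionised by the catalyst so that material drains to the irreversible C-alkylation product. The closest known reaction types are the palladium-catalysed enantioselective intermolecular allylic dearomatisation of 1-substituted 2-naphthols with ligands of this family and the non-asymmetric dearomative C-prenylation of acylphloroglucinols; the ligand must decide the face because the nearest stereocentres are four or more bonds away.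

Step 20
Reactants: 28 dearomatised enol lactone
Product: 29 (3S)-3-[(2R,3R,6R)-6-CBM-5-hydroxy-2,3-dimethyl-6-(3-methylbut-2-en-1-yl)-4,7-dioxo-3,4,6,7-tetrahydro-2H-chromen-8-yl]-3-phenylpropanoic acid (CNP0103716.3)
Conditions: LiOH (3 equiv), THF/H2O (3:1), 0 °C; then 1 M HCl to pH 3
Reagents that add atoms: lithium hydroxide, [Li+].[OH-]
Why: Hydroxide opens the activated enol lactone; the C1 enolate and carboxylate formed are protonated on work-up, and the ring tautomerises to the C1 ketone / C5 enol form. Once ring A is an anion, further deprotonation at C3′ is disfavoured, which should protect ring B during the short cold reaction.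

## Compound list

1 | (1S,5S)-(−)-verbenone (4,6,6-trimethylbicyclo[3.1.1]hept-3-en-2-one) | CC1=CC(=O)[C@H]2C[C@@H]1C2(C)C | starting material
2 | (1S,3R)-3-acetyl-2,2-dimethylcyclobutane-1-carboxylic acid | CC(=O)[C@@H]1C[C@H](C(=O)O)C1(C)C | intermediate
3 | (1S,3S)-2,2-dimethyl-3-(prop-1-en-2-yl)cyclobutane-1-carboxylic acid | C=C(C)[C@@H]1C[C@H](C(=O)O)C1(C)C | intermediate
4 | [(1S,3S)-2,2-dimethyl-3-(prop-1-en-2-yl)cyclobutyl]methanol | C=C(C)[C@@H]1C[C@H](CO)C1(C)C | intermediate
5 | (1S,3S)-1-(iodomethyl)-2,2-dimethyl-3-(prop-1-en-2-yl)cyclobutane | C=C(C)[C@@H]1C[C@H](CI)C1(C)C | intermediate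
6 | phloroglucinol (benzene-1,3,5-triol) | Oc1cc(O)cc(O)c1 | starting material
7 | 5-{[tri(propan-2-yl)silyl]oxy}benzene-1,3-diol | CC(C)[Si](Oc1cc(O)cc(O)c1)(C(C)C)C(C)C | intermediate
8 | [3,5-bis(methoxymethoxy)phenoxy]tri(propan-2-yl)silane | COCOc1cc(OCOC)cc(O[Si](C(C)C)(C(C)C)C(C)C)c1 | intermediate
9 | {2,6-bis(methoxymethoxy)-4-[tri(propan-2-yl)silyloxy]phenyl}lithium | [Li]c1c(OCOC)cc(O[Si](C(C)C)(C(C)C)C(C)C)cc1OCOC | intermediate (not isolated)
10 | [4-iodo-3,5-bis(methoxymethoxy)phenoxy]tri(propan-2-yl)silane | COCOc1cc(O[Si](C(C)C)(C(C)C)C(C)C)cc(OCOC)c1I | intermediate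
11 | {[(1S,3S)-2,2-dimethyl-3-(prop-1-en-2-yl)cyclobutyl]methyl}zinc iodide | C=C(C)[C@@H]1C[C@H](C[Zn]I)C1(C)C | intermediate (not isolated)
12 | [4-CBM-3,5-bis(methoxymethoxy)phenoxy]tri(propan-2-yl)silane | C=C(C)[C@@H]1C[C@H](Cc2c(OCOC)cc(O[Si](C(C)C)(C(C)C)C(C)C)cc2OCOC)C1(C)C | intermediate
13 | 4-CBM-3,5-bis(methoxymethoxy)phenol | C=C(C)[C@@H]1C[C@H](Cc2c(OCOC)cc(O)cc2OCOC)C1(C)C | intermediate
14 | 2-bromo-4-CBM-3,5-bis(methoxymethoxy)phenol | C=C(C)[C@@H]1C[C@H](Cc2c(OCOC)cc(O)c(Br)c2OCOC)C1(C)C | intermediate
15 | tigloyl chloride, (E)-2-methylbut-2-enoyl chloride | C/C=C(\C)C(=O)Cl | starting material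
16 | (E)-N-methoxy-N,2-dimethylbut-2-enamide | C/C=C(\C)C(=O)N(C)OC | intermediate
17 | lithium 2-lithio-4-CBM-3,5-bis(methoxymethoxy)phenoxide | C=C(C)[C@@H]1C[C@H](Cc2c(OCOC)cc(O[Li])c([Li])c2OCOC)C1(C)C | intermediate (not isolated)
18 | (E)-1-[3-CBM-6-hydroxy-2,4-bis(methoxymethoxy)phenyl]-2-methylbut-2-en-1-one (key-step precursor) | C=C(C)[C@@H]1C[C@H](Cc2c(OCOC)cc(O)c(C(=O)/C(C)=C/C)c2OCOC)C1(C)C | intermediate
19 | (2R,3S)-6-CBM-5,7-bis(methoxymethoxy)-2,3-dimethylchroman-4-one (cis epimer) | C=C(C)[C@@H]1C[C@H](Cc2c(OCOC)cc3O[C@H](C)[C@H](C)C(=O)c3c2OCOC)C1(C)C | intermediate (not isolated)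
20 | (2R,3R)-6-CBM-5,7-bis(methoxymethoxy)-2,3-dimethylchroman-4-one (key-step product) | C=C(C)[C@@H]1C[C@H](Cc2c(OCOC)cc3O[C@H](C)[C@@H](C)C(=O)c3c2OCOC)C1(C)C | intermediate
21 | (2R,3R)-6-CBM-5,7-dihydroxy-2,3-dimethylchroman-4-one | C=C(C)[C@@H]1C[C@H](Cc2c(O)cc3O[C@H](C)[C@@H](C)C(=O)c3c2O)C1(C)C | intermediate
22 | (2R,3R)-6-CBM-5-hydroxy-2,3-dimethyl-4-oxochroman-7-yl prop-2-ynoate | C=C(C)[C@@H]1C[C@H](Cc2c(OC(=O)C#C)cc3O[C@H](C)[C@@H](C)C(=O)c3c2O)C1(C)C | intermediate
23 | coumarin: lactone O1–C(=O)–CH=CH–C2 fused on ring A of 21, C5–OH free, 2′R,3′R | C=C(C)[C@@H]1C[C@H](Cc2c3OC(=O)C=Cc3c4O[C@H](C)[C@@H](C)C(=O)c4c2O)C1(C)C | intermediate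
24 | phenylboronic acid | OB(O)c1ccccc1 | starting material
25 | (4S)-4-phenyl-3,4-dihydrocoumarin derived from 23, 2′R,3′R | C=C(C)[C@@H]1C[C@H](Cc2c3OC(=O)C[C@@H](c5ccccc5)c3c4O[C@H](C)[C@@H](C)C(=O)c4c2O)C1(C)C | intermediate
26 | prenol (3-methylbut-2-en-1-ol) | CC(C)=CCO | starting material
27 | tert-butyl 3-methylbut-2-en-1-yl carbonate | CC(C)=CCOC(=O)OC(C)(C)C | intermediate
28 | dearomatised enol lactone: C6 carries prenyl and CBM (6S by the sequence rule), C5 ketone, C3=C4, C1=C2 enol lactone, benzylic carbon S, 2′R,3′R | C=C(C)[C@@H]1C[C@H](C[C@@]2(CC=C(C)C)C3=C([C@H](c5ccccc5)CC(=O)O3)C4=C(C(=O)[C@H](C)[C@@H](C)O4)C2=O)C1(C)C | intermediate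
29 | (3S)-3-[(2R,3R,6R)-6-CBM-5-hydroxy-2,3-dimethyl-6-(3-methylbut-2-en-1-yl)-4,7-dioxo-3,4,6,7-tetrahydro-2H-chromen-8-yl]-3-phenylpropanoic acid (CNP0103716.3) | C=C(C)[C@@H]1C[C@H](C[C@@]2(CC=C(C)C)C(=O)C([C@@H](CC(=O)O)c3ccccc3)=C3O[C@H](C)[C@@H](C)C(=O)C3=C2O)C1(C)C | target

## Step count and least certain steps

Total: 20 steps, two of which (11 and 18) are one-step reagent preparations. Longest linear sequence: 15 steps (1, 2, 3, 4, 8, 9, 10, 12, 13, 14, 15, 16, 17, 19, 20).

**Step 19 (dearomative prenylation).** The phenoxide may be alkylated on oxygen faster than the catalyst can return the ether to the ion pair. Attack may go through the substituted allyl terminus or at C2. The ligand may fail to distinguish the two faces of a ring whose stereocentres are remote. Fallback with known chemistry, setting out from 25 and rejoining at 29: methanolysis of the lactone (NaOMe, MeOH, 0 °C) would give methyl (3S)-3-[(2R,3R)-6-CBM-5,7-dihydroxy-2,3-dimethyl-4-oxochroman-8-yl]-3-phenylpropanoate F1. Its dianion, with both ring A hydroxyls deprotonated, would be treated in the same flask with prenyl bromide, the classical dearomative C-alkylation of acylphloroglucinols at the carbon between two phenoxide oxygens. This would give the methyl ester of the target F2 together with its C6 epimer F3, to be separated by preparative HPLC. Saponification of F2 (LiOH, THF/H2O) would give 29.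

**Step 13 (key step).** Face selection at C2′ may be insufficient for this hindered ketone, which is twisted by the O5 acetal and the C6 substituent. Prolonged equilibration of C3′ may also let the ring open and reclose, eroding C2′. Fallback, setting out from 18 and rejoining at 20: closure with triethylamine and no chiral catalyst would give 20 together with the (2S,3S)-diastereomer F4. The two are diastereomers because of the cyclobutane and would be separated by preparative chromatography on a chiral stationary phase. F4 would be returned to the mixture by base-mediated ring opening and reclosure, so the unwanted isomer is recycled.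

**Step 17 (phenyl addition).** Insertion may be slow because O3 is peri to the reacting carbon, so that protodeboronation of 24 wins, or the face selectivity may fall. Fallback, setting out from 21 and rejoining at 25 (steps 15–17 are bypassed): iminium-catalysed Friedel–Crafts alkylation of C2 with (E)-cinnamaldehyde (diarylprolinol silyl ether, benzoic acid, toluene), followed by closure of the aldehyde onto O1, would give the lactol (4S)-2-hydroxy-4-phenyl-3,4-dihydro-2H-pyran fused on ring A F5. Oxidation of the lactol (Ag2CO3 on Celite, toluene) would give 25.

**Step 8 (Negishi coupling).** Zinc insertion passes through a surface-bound cyclobutylcarbinyl radical that could ring-open towards the gem-dimethyl carbon. Oxidative addition and transmetalation at the di-ortho-substituted iodide may be slow enough for β-hydride elimination or reduction to intervene. Fallback, setting out from 4 and 8 and rejoining at 12: the alcohol would be converted (Tf2O, 2,6-lutidine, −78 °C) into [(1S,3S)-2,2-dimethyl-3-(prop-1-en-2-yl)cyclobutyl]methyl trifluoromethanesulfonate F6. Aryllithium 9, made from 8 as in step 7, would displace the triflate in the presence of CuI (10 mol %). This is a polar substitution with no radical and no palladium.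

**Step 16 (gold-catalysed hydroarylation).** The cationic catalyst may be sequestered by the chelating hydroxy ketone, or the activated propiolate may be consumed by hydration or oligomerisation before C2 attacks. Fallback, setting out from 21 and rejoining at 23 (22 is bypassed): magnesium-mediated ortho-formylation (MgCl2, Et3N, paraformaldehyde, THF) would give (2R,3R)-6-CBM-5,7-dihydroxy-2,3-dimethyl-4-oxochromane-8-carbaldehyde F7. Ketenylidenetriphenylphosphorane would then add the O1 hydroxyl, and the resulting ester ylide would close onto the aldehyde by intramolecular Wittig reaction to give 23.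

## Further compounds

F1 | step 19 | methyl (3S)-3-[(2R,3R)-6-CBM-5,7-dihydroxy-2,3-dimethyl-4-oxochroman-8-yl]-3-phenylpropanoate | C=C(C)[C@@H]1C[C@H](Cc2c(O)c([C@@H](CC(=O)OC)c5ccccc5)c3O[C@H](C)[C@@H](C)C(=O)c3c2O)C1(C)C
F2 | step 19 | methyl ester of 29 (6R) | C=C(C)[C@@H]1C[C@H](C[C@@]2(CC=C(C)C)C(=O)C([C@@H](CC(=O)OC)c3ccccc3)=C3O[C@H](C)[C@@H](C)C(=O)C3=C2O)C1(C)C
F3 | step 19 | C6 epimer of F2 (6S) | C=C(C)[C@@H]1C[C@H](C[C@]2(CC=C(C)C)C(=O)C([C@@H](CC(=O)OC)c3ccccc3)=C3O[C@H](C)[C@@H](C)C(=O)C3=C2O)C1(C)C
F4 | step 13 | (2S,3S)-6-CBM-5,7-bis(methoxymethoxy)-2,3-dimethylchroman-4-one | C=C(C)[C@@H]1C[C@H](Cc2c(OCOC)cc3O[C@@H](C)[C@H](C)C(=O)c3c2OCOC)C1(C)C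
F5 | step 17 | lactol of 25: (4S)-2-hydroxy-4-phenyl-3,4-dihydro-2H-pyran ring in place of the lactone, mixture at the hemiacetal carbon | C=C(C)[C@@H]1C[C@H](Cc2c3OC(O)C[C@@H](c5ccccc5)c3c4O[C@H](C)[C@@H](C)C(=O)c4c2O)C1(C)C
F6 | step 8 | [(1S,3S)-2,2-dimethyl-3-(prop-1-en-2-yl)cyclobutyl]methyl trifluoromethanesulfonate | C=C(C)[C@@H]1C[C@H](COS(=O)(=O)C(F)(F)F)C1(C)C
F7 | step 16 | (2R,3R)-6-CBM-5,7-dihydroxy-2,3-dimethyl-4-oxochromane-8-carbaldehyde | C=C(C)[C@@H]1C[C@H](Cc2c(O)c(C=O)c3O[C@H](C)[C@@H](C)C(=O)c3c2O)C1(C)C
A1 | alternative 1 | ethyl 3-[(1S)-2,2-dimethyl-3-oxocyclobutyl]propanoate | O=C1C[C@H](CCC(=O)OCC)C1(C)C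
A2 | alternative 1 | ethyl pent-4-enoate | C=CCCC(=O)OCC
A3 | alternative 1 | 1-(trans-2,5-dimethylpyrrolidin-1-yl)-2-methylpropan-1-one (one enantiomer; the structure does not show the hand of the auxiliary) | CC(C)C(=O)N1C(C)CCC1C
A4 | alternative 2 | 2-(trimethylsilyl)ethyl ester of 29 | C=C(C)[C@@H]1C[C@H](C[C@@]2(CC=C(C)C)C(=O)C([C@@H](CC(=O)OCC[Si](C)(C)C)c3ccccc3)=C3O[C@H](C)[C@@H](C)C(=O)C3=C2O)C1(C)C
A5 | alternative 2 | open-chain precursor of A4: dihydropyranone with the C5 ketone / C6 quaternary / C1 methyl ester unit on C4 and the CH2CH(Ph)CH2CO2CH2CH2SiMe3 chain on C3 | C=C(C)[C@@H]1C[C@H](C[C@@](CC=C(C)C)(C(=O)OC)C(=O)C2=C(C[C@@H](CC(=O)OCC[Si](C)(C)C)c3ccccc3)O[C@H](C)[C@@H](C)C2=O)C1(C)C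
A6 | alternative 3 | ring A phenol with C5–OH, C1–OEt, chiral ether on O3 and CBM on C6 | C=C(C)[C@@H]1C[C@H](Cc2c(O)cc(O[C@H](C)[C@@H](C)CO[Si](C)(C)C(C)(C)C)cc2OCC)C1(C)C
A7 | alternative 3 | 4-CBM-3-ethoxycyclobut-2-en-1-one (mixture at ring C4) | C=C(C)[C@@H]1C[C@H](CC2C(=O)C=C2OCC)C1(C)C
A8 | alternative 3 | tert-butyl{[(2-methyl-3-ethynyloxy)butyl]oxy}dimethylsilane with the ring B configuration | C#CO[C@H](C)[C@@H](C)CO[Si](C)(C)C(C)(C)C
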